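The readings were computed for substances that don't exist; noise was put on by code.

The vessel was closed, stirred and isothermal, and J met Z in it; I had the dusk and midnight runs to judge the new flasks by.

| setting | dusk | midnight | east | south-east | south-west |
|---|---|---|---|---|---|
| J | 0.0050 M | 0.0050 M | 0.0050 M | 0.0050 M | 0.0050 M |
| Z | 1.4 mM | 10 mM | 2.50 mM | 12.5 mM | 15.0 mM |
| remark | run made earlier | run made earlier |  |  |  |
| time |  |  | 2.0 min | 2.0 min | 2.0 min |

- dusk (time / s: Q / %, J / %): 30.0: 17.8, 75.0; 60.0: 16.9, 76.4; 90.0: 15.4, 77.1; 120: 14.8, 73.5
- midnight (time / s: Q / %, J / %): 15.0: 18.9, 7.6; 40.0: 16.3, 2.2; 80.0: 11.6, 0.3; 120: 8.3, 0.4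

(scatter of a reading: 1 percentage point)

- steps that have been proposed: J + Z -> Q + E; Z + Q <-> L + E; Q + E -> X

* Q at the end, in percent of the J charged, for each flask in turn (east, south-east, south-west)

I ordered the flask by time. Two midnight readings put the half-life of J near 14.0 s, and the dusk readings of J already stood flat, within their scatter, by 30.0 s. Q faded more slowly, its readings giving a half-life near 82.8 s at midnight and near 338 s at dusk. So I expected a flask short of Z to stop turning J early and then spend the remaining time on its Q.

The dusk plateau then gave a price. Its J readings average 75.5%, so 1.22 mM of J turned for 1.4 mM of Z. Taking that Z as used, I defined the Z price, the Z used per J turned, and read it from the dusk readings as 1.14. Each J turned takes one Z, and each L standing in the flask has taken another, so the price less one is the share of the turned J standing as L, and two less the price is the share standing as Q and X together.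

In east, at the dusk price, 2.50 mM of Z buys 2.19 mM of J, so I took Z as the limiting reagent. For east I reckoned 56.2% of J left and Q plus X at 37.5% of the J charged. I made no figure for the flasks with more Z. The forecast gave 17%, 5% and 3.5%, and said of Q in the midnight run that “excess Z drives it towards L”.

The flasks gave 19.9%, 6.31% and 5.09%, within the forecast's margin.

    J + Z → Q + E (k = 43.0 L mol⁻¹ s⁻¹)
    Z + Q ⇌ L + E (K = 16.0, k = 76.0 L mol⁻¹ s⁻¹)
    Q + E → X (k = 3.20 L mol⁻¹ s⁻¹)

In east at 0.0528 min, J + Z used Z 2.6 times as fast as the forward Z + Q step. By 2.0 min the price there stood at 1.15, with J at 57% and Q plus X at 36.6%, against my 37.5%. In south-east the price stood at 1.66 by 2.0 min, which puts 34.5% of the turned J in Q and X together, and Q itself stood at 6.31% of the J charged.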